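**Plan**
1. Retrosynthesis: the C4 ketone is taken back to a benzylic methyl ether, and ring C is then cut at O1–C2 and C3–C4 in one operation.
2. Enabling feature: ring C is the O1–C8a–C4a–C4 heterodiene of a ring-A salicylaldehyde joined to a C2–C3 unit that is the vinyl group of 4-(prenyloxy)styrene; the C4 oxygen comes from trimethyl orthoformate.
3. Forward order: ring A (C-prenylation, then bis-silylation of 2,4,6-trihydroxybenzaldehyde) and ring B (O-prenylation, then Wittig methylenation of 4-hydroxybenzaldehyde) are made separately; ring C closes last in a three-component cationic ortho-quinone methide [4+2] annulation.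
4. End game: hydrolysis of the C4 methyl ether, oxidation to the ketone, buffered desilylation.
5. Stereochemistry: the only stereocentre of the target, C2 (S), is set in the annulation by a confined chiral Brønsted acid; C4 forms cis to it and is only transient; later steps avoid base so that the flavanone cannot racemise through the chalcone.

Key step: step 5

Assumption: the sense of induction of a given antipode of the chiral acid cannot be derived a priori for this substrate; the catalyst is used as the enantiomer that a trial shows to give 2S.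

**Step 1**
Reactants: 1 2,4,6-trihydroxybenzaldehyde; 2 prenyl bromide (1-bromo-3-methylbut-2-ene)
Product: 3 2,4,6-trihydroxy-3-(3-methylbut-2-enyl)benzaldehyde
Conditions: 2 (1.0 equiv), DBU (1.1 equiv), THF, 0 °C to rt
Reagents that add atoms: none
Why: C-prenylation of the ambident phloroglucinol-type phenoxide by the soft allylic bromide (Friedel–Crafts-type C-allylation), in which C3 and C5 are equivalent so that only one mono-C-prenyl isomer can form and one equivalent of 2 holds back double and O-alkylation.

**Step 2**
Reactants: 3 2,4,6-trihydroxy-3-(3-methylbut-2-enyl)benzaldehyde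
Product: 4 4,6-bis(tert-butyldimethylsilyloxy)-2-hydroxy-3-(3-methylbut-2-enyl)benzaldehyde
Conditions: TBSCl (2.1 equiv), imidazole (4 equiv), CH2Cl2/DMF, 0 °C
Reagents that add atoms: tert-butyldimethylsilyl chloride, CC(C)(C)[Si](C)(C)Cl
Why: Silyl ether formation in which the bulky chlorosilane should take the para hydroxyl (most acidic, not chelated) and the ortho hydroxyl next to C5–H, leaving the hydroxyl squeezed between the prenyl group and the chelating aldehyde free; the regiochemistry is to be confirmed by HMBC/NOE before use.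

**Step 3**
Reactants: 5 4-hydroxybenzaldehyde; 2 prenyl bromide
Product: 6 4-(3-methylbut-2-enyloxy)benzaldehyde
Conditions: 2 (1.1 equiv), K2CO3, acetone, reflux
Reagents that add atoms: none
Why: Williamson ether synthesis, SN2 attack of the phenoxide on the primary allylic bromide, with no competing C-alkylation expected for this electron-poor phenol.

**Step 4**
Reactants: 6 4-(3-methylbut-2-enyloxy)benzaldehyde
Product: 7 4-(3-methylbut-2-enyloxy)styrene
Conditions: Ph3PCH3Br, KOtBu, THF, 0 °C to rt; product kept cold over BHT
Reagents that add atoms: methyltriphenylphosphonium bromide, C[P+](c1ccccc1)(c1ccccc1)c1ccccc1.[Br-]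
Why: Wittig methylenation of an aryl aldehyde by the non-stabilised ylide, to which the prenyl ether is inert.

**Step 5**
Reactants: 4 4,6-bis(tert-butyldimethylsilyloxy)-2-hydroxy-3-(3-methylbut-2-enyl)benzaldehyde; 7 4-(3-methylbut-2-enyloxy)styrene; 8 trimethyl orthoformate
Product: 11 (2S,4S)-5,7-bis(tert-butyldimethylsilyloxy)-4-methoxy-8-(3-methylbut-2-enyl)-2-[4-(3-methylbut-2-enyloxy)phenyl]chroman, via dimethyl acetal 9 (not isolated), via O-methyl oxocarbenium ion 10 (not isolated)
Conditions: IDPi (confined BINOL-derived imidodiphosphorimidate, 5 mol %; enantiomer chosen for (2S,4S)-11), 8 (1.5 equiv), 5 Å MS, CHCl3, 0 °C; then 7 (1.5 equiv, slow addition), −40 °C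
Reagents that add atoms: none
Why: Proposed new method: acid-catalysed exchange of 4 with 8 gives acetal 9, whose ionisation yields the O-methyl oxocarbenium ion 10, a cationic ortho-quinone methide hydrogen-bonded through its phenol to the confined chiral IDPi anion; the CH2 terminus of 7 attacks the cationic carbon (C3–C4) and the phenol oxygen then captures the developing 4-alkoxybenzylic cation (O1–C2) in an asynchronous inverse-electron-demand hetero-[4+2] addition. The closest known reaction types are the racemic acid-catalysed three-component coupling of salicylaldehydes, orthoformates and styrenes to cis-4-alkoxy-2-arylchromans and the chiral-acid-controlled (phosphoric acid, IDPi) cycloadditions of styrenes with ortho-quinone methides and oxocarbenium ions; what is new is their combination in enantioselective form. Ring C closes by 6-endo capture of the benzylic cation by O1 through a half-chair transition state, which amounts to a formal hetero-Diels–Alder closure. C4 is fixed when the anion-shielded face of 10 is attacked, and C2 follows from the suprafacial closure that puts aryl and methoxy cis (both pseudo-equatorial), so the catalyst's choice of styrene enantioface sets 2S while C4 serves only as a relay that is oxidised away later. The step needs chemoselectivity for the styrene over the two prenyl alkenes and the regiochemistry terminus-to-C4 and benzylic-carbon-to-O1: the 4-alkoxystyrene is by far the most nucleophilic alkene and gives the only benzylic cation, the two silyloxy groups stabilise 10, and with O7 silylated and the C2 hydroxyl engaged in the cation no phenol is free to cyclise onto the C-prenyl group. Any trans isomer is removed by chromatography at this stage, because after loss of C4 it could carry the wrong C2 configuration into the ketone.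

**Step 6**
Reactants: 11 (2S,4S)-5,7-bis(tert-butyldimethylsilyloxy)-4-methoxy-8-(3-methylbut-2-enyl)-2-[4-(3-methylbut-2-enyloxy)phenyl]chroman
Product: 12 (2S)-5,7-bis(tert-butyldimethylsilyloxy)-8-(3-methylbut-2-enyl)-2-[4-(3-methylbut-2-enyloxy)phenyl]chroman-4-ol (both C4 epimers)
Conditions: PPTS (0.2 equiv), THF/H2O 4:1, rt; neutral work-up, used crude
Reagents that add atoms: water, O
Why: Acid-catalysed SN1 hydrolysis (solvolysis) of the benzylic methyl ether, in which ionisation at C4 is assisted by O1 and the 5- and 7-silyloxy groups so that a weak acid suffices and the aryl silyl ethers, both prenyl groups and C2 are spared, while loss of configuration at C4 is of no consequence because that carbon becomes the carbonyl.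

**Step 7**
Reactants: 12 (2S)-5,7-bis(tert-butyldimethylsilyloxy)-8-(3-methylbut-2-enyl)-2-[4-(3-methylbut-2-enyloxy)phenyl]chroman-4-ol
Product: 13 (2S)-5,7-bis(tert-butyldimethylsilyloxy)-8-(3-methylbut-2-enyl)-2-[4-(3-methylbut-2-enyloxy)phenyl]chroman-4-one
Conditions: TPAP (5 mol %), NMO (1.5 equiv), 4 Å MS, CH2Cl2, rt
Reagents that add atoms: none
Why: Ley–Griffith oxidation of the secondary benzylic alcohol under neutral, anhydrous conditions, which should leave the trisubstituted alkenes, the silyl ethers and C2–H untouched and converge both C4 epimers on one ketone.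

**Step 8**
Reactants: 13 (2S)-5,7-bis(tert-butyldimethylsilyloxy)-8-(3-methylbut-2-enyl)-2-[4-(3-methylbut-2-enyloxy)phenyl]chroman-4-one
Product: 14 (2S)-5,7-dihydroxy-8-(3-methylbut-2-enyl)-2-[4-(3-methylbut-2-enyloxy)phenyl]chroman-4-one (CNP0558191.1)
Conditions: TBAF (2.5 equiv), AcOH (2.5 equiv), THF, 0 °C
Reagents that add atoms: none
Why: Fluoride-induced cleavage of the two aryl silyl ethers, with acetic acid protonating the phenoxides as they form so that the E1cB ring opening to the chalcone, the usual racemisation path of flavanones, is suppressed and C2 stays S.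

**Compound list**
1 | 2,4,6-trihydroxybenzaldehyde | O=Cc1c(O)cc(O)cc1O | starting material
2 | prenyl bromide (1-bromo-3-methylbut-2-ene) | CC(C)=CCBr | starting material
3 | 2,4,6-trihydroxy-3-(3-methylbut-2-enyl)benzaldehyde | O=Cc1c(O)c(CC=C(C)C)c(O)cc1O | intermediate
4 | 4,6-bis(tert-butyldimethylsilyloxy)-2-hydroxy-3-(3-methylbut-2-enyl)benzaldehyde | O=Cc1c(O)c(CC=C(C)C)c(O[Si](C)(C)C(C)(C)C)cc1O[Si](C)(C)C(C)(C)C | intermediate
5 | 4-hydroxybenzaldehyde | O=Cc1ccc(O)cc1 | starting material
6 | 4-(3-methylbut-2-enyloxy)benzaldehyde | CC(C)=CCOc1ccc(C=O)cc1 | intermediate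
7 | 4-(3-methylbut-2-enyloxy)styrene | C=Cc1ccc(OCC=C(C)C)cc1 | intermediate
8 | trimethyl orthoformate | COC(OC)OC | starting material
9 | dimethyl acetal of 4, 2-(dimethoxymethyl)-3,5-bis(tert-butyldimethylsilyloxy)-6-(3-methylbut-2-enyl)phenol (not isolated) | COC(OC)c1c(O)c(CC=C(C)C)c(O[Si](C)(C)C(C)(C)C)cc1O[Si](C)(C)C(C)(C)C | intermediate
10 | O-methyl oxocarbenium ion of 4 (cationic ortho-quinone methide, ion pair with the IDPi anion, not isolated) | C[O+]=Cc1c(O)c(CC=C(C)C)c(O[Si](C)(C)C(C)(C)C)cc1O[Si](C)(C)C(C)(C)C | intermediate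
11 | (2S,4S)-5,7-bis(tert-butyldimethylsilyloxy)-4-methoxy-8-(3-methylbut-2-enyl)-2-[4-(3-methylbut-2-enyloxy)phenyl]chroman (2,4-cis) | CC(C)=CCOc1ccc([C@@H]2C[C@H](OC)c3c(O[Si](C)(C)C(C)(C)C)cc(O[Si](C)(C)C(C)(C)C)c(CC=C(C)C)c3O2)cc1 | intermediate
12 | (2S)-5,7-bis(tert-butyldimethylsilyloxy)-8-(3-methylbut-2-enyl)-2-[4-(3-methylbut-2-enyloxy)phenyl]chroman-4-ol, mixture of C4 epimers | CC(C)=CCOc1ccc([C@@H]2CC(O)c3c(O[Si](C)(C)C(C)(C)C)cc(O[Si](C)(C)C(C)(C)C)c(CC=C(C)C)c3O2)cc1 | intermediate
13 | (2S)-5,7-bis(tert-butyldimethylsilyloxy)-8-(3-methylbut-2-enyl)-2-[4-(3-methylbut-2-enyloxy)phenyl]chroman-4-one | CC(C)=CCOc1ccc([C@@H]2CC(=O)c3c(O[Si](C)(C)C(C)(C)C)cc(O[Si](C)(C)C(C)(C)C)c(CC=C(C)C)c3O2)cc1 | intermediate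
14 | (2S)-5,7-dihydroxy-8-(3-methylbut-2-enyl)-2-[4-(3-methylbut-2-enyloxy)phenyl]chroman-4-one (CNP0558191.1) | CC(C)=CCOc1ccc([C@@H]2CC(=O)c3c(O)cc(O)c(CC=C(C)C)c3O2)cc1 | target

**Step count**
Total: 8 steps. Longest linear sequence: 6 steps (steps 1, 2, 5, 6, 7, 8); steps 3 and 4 form the second branch.

**Steps most likely to fail**

1. Step 5. The chiral anion may not discriminate the styrene enantiofaces well enough, the ring closure may not be cleanly cis, or the strong acid may polymerise the styrene or attack a prenyl group before the annulation is complete. The fallback sets out from 4 (with 7 and 8) and uses only known chemistry. The coupling would be run in its racemic form with Sc(OTf)3 (10 mol %) in CH2Cl2 at rt to give the racemic cis-4-methoxyflavan F1. Hydrolysis as in step 6 would give the racemic flavan-4-ol F2, and Ley–Griffith oxidation as in step 7 the racemic ketone F3. F3 would then be resolved kinetically by Noyori asymmetric transfer hydrogenation, RuCl(p-cymene)[(R,R)-TsDPEN] in HCO2H/Et3N, stopped near half conversion. On the usual model this catalyst delivers hydride to give a 4R alcohol on the face anti to the 2-aryl group, so it should consume the 2R ketone as the cis-(2R,4R)-flavan-4-ol F4 and leave the 2S ketone. The route is rejoined at 13.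

2. Step 2. Silylation may take place at the hydroxyl flanked by the prenyl group instead of the one next to C5–H, or run on to the tris-silyl ether, which would send material into the 6-prenyl series or give mixtures that are hard to separate. The fallback sets out from 1 and fixes the regiochemistry by construction; it also bypasses step 1. Bis-silylation of 1 (TBSCl, imidazole) would give 2-hydroxy-4,6-bis(tert-butyldimethylsilyloxy)benzaldehyde F5, in which the two ortho hydroxyls were equivalent. Tsuji–Trost O-alkylation with tert-butyl 2-methylbut-3-en-2-yl carbonate and Pd(PPh3)4 in THF at 0 °C would give the 1,1-dimethylallyl ether 2-(2-methylbut-3-en-2-yloxy)-4,6-bis(tert-butyldimethylsilyloxy)benzaldehyde F6. An aromatic Claisen rearrangement (toluene, 110 °C, or catalytic Eu(fod)3) can only deliver the prenyl group to the one free ortho carbon, next to the liberated hydroxyl. The route is rejoined at 4.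

3. Step 6. The C4 cation may partition to elimination (flav-3-ene) or to Friedel–Crafts self-condensation through C6 instead of capturing water, or the labile alcohol may decompose before it is oxidised. The fallback sets out from 11 and replaces solvolysis by hydride abstraction: DDQ (1.1 equiv) in CH2Cl2/pH 7 buffer at 0 °C should remove the C4 hydride, and water converts the resulting methoxy oxocarbenium directly into the ketone through its hemiketal. Low temperature and a small excess of oxidant are meant to spare the aryl prenyl ether. The route is rejoined at 13, and this fallback makes no new compound (F0).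

**Further compounds**
F1 | step 5 | racemic cis-5,7-bis(tert-butyldimethylsilyloxy)-4-methoxy-8-(3-methylbut-2-enyl)-2-[4-(3-methylbut-2-enyloxy)phenyl]chroman, (2S,4S) and (2R,4R) | CC(C)=CCOc1ccc([C@@H]2C[C@H](OC)c3c(O[Si](C)(C)C(C)(C)C)cc(O[Si](C)(C)C(C)(C)C)c(CC=C(C)C)c3O2)cc1.CC(C)=CCOc1ccc([C@H]2C[C@@H](OC)c3c(O[Si](C)(C)C(C)(C)C)cc(O[Si](C)(C)C(C)(C)C)c(CC=C(C)C)c3O2)cc1
F2 | step 5 | racemic 5,7-bis(tert-butyldimethylsilyloxy)-8-(3-methylbut-2-enyl)-2-[4-(3-methylbut-2-enyloxy)phenyl]chroman-4-ol, both C2 enantiomers, C4 epimers | CC(C)=CCOc1ccc([C@@H]2CC(O)c3c(O[Si](C)(C)C(C)(C)C)cc(O[Si](C)(C)C(C)(C)C)c(CC=C(C)C)c3O2)cc1.CC(C)=CCOc1ccc([C@H]2CC(O)c3c(O[Si](C)(C)C(C)(C)C)cc(O[Si](C)(C)C(C)(C)C)c(CC=C(C)C)c3O2)cc1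
F3 | step 5 | racemic 5,7-bis(tert-butyldimethylsilyloxy)-8-(3-methylbut-2-enyl)-2-[4-(3-methylbut-2-enyloxy)phenyl]chroman-4-one, (2S) and (2R) | CC(C)=CCOc1ccc([C@@H]2CC(=O)c3c(O[Si](C)(C)C(C)(C)C)cc(O[Si](C)(C)C(C)(C)C)c(CC=C(C)C)c3O2)cc1.CC(C)=CCOc1ccc([C@H]2CC(=O)c3c(O[Si](C)(C)C(C)(C)C)cc(O[Si](C)(C)C(C)(C)C)c(CC=C(C)C)c3O2)cc1
F4 | step 5 | (2R,4R)-5,7-bis(tert-butyldimethylsilyloxy)-8-(3-methylbut-2-enyl)-2-[4-(3-methylbut-2-enyloxy)phenyl]chroman-4-ol (2,4-cis) | CC(C)=CCOc1ccc([C@H]2C[C@@H](O)c3c(O[Si](C)(C)C(C)(C)C)cc(O[Si](C)(C)C(C)(C)C)c(CC=C(C)C)c3O2)cc1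
F5 | step 2 | 2-hydroxy-4,6-bis(tert-butyldimethylsilyloxy)benzaldehyde | O=Cc1c(O)cc(O[Si](C)(C)C(C)(C)C)cc1O[Si](C)(C)C(C)(C)C
F6 | step 2 | 2-(2-methylbut-3-en-2-yloxy)-4,6-bis(tert-butyldimethylsilyloxy)benzaldehyde | O=Cc1c(OC(C)(C)C=C)cc(O[Si](C)(C)C(C)(C)C)cc1O[Si](C)(C)C(C)(C)C
F0 | step 6 | none | none
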